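**Retrosynthetic overview**

1. Numbering used below: ring C1 (C=O), C2 (C–OAc), C3 (C–Me), C4 (CH–OH), C5 (CH2), C6 (alkylidene carbon); side chain C7 (=C–Me), C8 (CH–O-angelate), C9–C11 (prenyl).
2. Enabling feature: in the exocyclic tetrasubstituted C6=C7 alkene of the cyclohexenone, the ring CH2 (C5) and C8 are cis and the methyl is cis to C1. The alkene is therefore the formal syn adduct of C5 and a C8 unit across a MeC≡C–C1 alkyne, so the C5–C6 ring bond and the alkene geometry can be made in one syn borylcupration/alkylation.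
3. Disconnections: angelate ester at C8–O; C7–C8 by reagent-controlled lithiation–borylation of an alkenyl boronate with a homoprenyl carbamate (sets C8); C5–C6 by copper-catalysed borylative cyclization of an iodo-enyne (key step); C1–C6 by propynyl addition to a lactol; C3–C4 by enamine aldol/lactonisation of 2-oxobutanoic acid with chloroacetaldehyde (sets C4).
4. Ring order: a temporary butenolide (step 1, opened in step 3) fixes the cis C2=C3 geometry; the six-membered carbocycle is closed in step 6; the diosphenol acetate is unveiled last (steps 10–12).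

Key step: step 6

Remark (assumption): C1 is carried as a mixture of epimers from step 3 to step 10, and C3 is stereorandom in 22 and 23. Both centres become sp2 in step 11, so they carry no descriptor in the SMILES; every other stereo-element is single.

**Step 1**
Reactants: 1 2-oxobutanoic acid; 2 chloroacetaldehyde
Product: 4 (5S)-5-(chloromethyl)-3-hydroxy-4-methylfuran-2(5H)-one, via aldol adduct 3 (not isolated)
Conditions: (R)-2-(pyrrolidin-2-yl)-1H-benzimidazole (10 mol%), CF3CO2H (10 mol%), THF, 0 °C to rt (2 as its 50 wt% aqueous solution)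
Reagents that add atoms: none
Why: Enamine-catalysed direct aldol of the α-keto acid (donor at its CH2) with the aldehyde, followed by spontaneous lactonisation and enolisation, is a known organocatalytic isotetronic acid synthesis; the D-proline-derived catalyst should set the carbinol carbon (C4 of the target; S here because CH2Cl outranks the ring carbon) through the usual hydrogen-bond-directed enamine transition state, and the second aldol centre is erased by enolisation.

**Step 2**
Reactants: 4 (5S)-5-(chloromethyl)-3-hydroxy-4-methylfuran-2(5H)-one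
Product: 5 (5S)-5-(chloromethyl)-4-methyl-3-(triisopropylsilyloxy)furan-2(5H)-one
Conditions: i-Pr3SiCl, imidazole, DMF, 0 °C to rt
Reagents that add atoms: triisopropylsilyl chloride, CC(C)[Si](Cl)(C(C)C)C(C)C
Why: O-silylation of the acidic enol hydroxyl (the only OH); the bulky triisopropylsilyl group is chosen so that it should neither migrate to the neighbouring alkoxide in step 3 nor be cleaved by alkoxide in step 6.

**Step 3**
Reactants: 5 (5S)-5-(chloromethyl)-4-methyl-3-(triisopropylsilyloxy)furan-2(5H)-one; 6 1-propynylmagnesium bromide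
Product: 8 (2S,3E)-1-chloro-3-methyl-4-(triisopropylsilyloxy)oct-3-en-6-yne-2,5-diol (epimers at the propargylic carbinol), via diisobutylaluminium lactolate 7 (not isolated)
Conditions: i-Bu2AlH, CH2Cl2, −78 °C; then 6, THF, −78 to 0 °C; Rochelle-salt work-up
Reagents that add atoms: none
Why: Half-reduction of the lactone to the aluminium lactolate and 1,2-addition of the alkynyl Grignard reagent to the aldehyde released on warming (lactone to lactol to diol) should open the ring with the C2=C3 geometry fixed by its ring origin (C1 and C4 cis); C1 forms as an epimeric mixture that is erased in step 11.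

**Step 4**
Reactants: 8 (2S,3E)-1-chloro-3-methyl-4-(triisopropylsilyloxy)oct-3-en-6-yne-2,5-diol
Product: 9 (2S,3E)-1-chloro-3-methyl-2,5-bis(triethylsilyloxy)-4-(triisopropylsilyloxy)oct-3-en-6-yne (propargylic epimers)
Conditions: Et3SiCl, imidazole, DMAP (cat.), DMF, 0 °C to rt
Reagents that add atoms: chlorotriethylsilane, CC[Si](Cl)(CC)CC
Why: Standard silylation of both secondary alcohols, needed so that no alkoxide can displace the halide (epoxide or cyclic ether formation) under the basic conditions of step 6.

**Step 5**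
Reactants: 9 (2S,3E)-1-chloro-3-methyl-2,5-bis(triethylsilyloxy)-4-(triisopropylsilyloxy)oct-3-en-6-yne
Product: 10 (2S,3E)-1-iodo-3-methyl-2,5-bis(triethylsilyloxy)-4-(triisopropylsilyloxy)oct-3-en-6-yne (propargylic epimers)
Conditions: NaI, NaHCO3, 2-butanone, 80 °C
Reagents that add atoms: sodium iodide, [Na+].[I-]
Why: Finkelstein halide exchange (SN2 at the primary carbon, driven by precipitation of NaCl) installs the better leaving group for the alkylation in step 6.

**Step 6**
Reactants: 10 (2S,3E)-1-iodo-3-methyl-2,5-bis(triethylsilyloxy)-4-(triisopropylsilyloxy)oct-3-en-6-yne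
Product: 12 2-[(1Z)-1-{(5R)-4-methyl-2,5-bis(triethylsilyloxy)-3-(triisopropylsilyloxy)cyclohex-3-en-1-ylidene}ethyl]-4,4,5,5-tetramethyl-1,3,2-dioxaborolane (boron cis to the ring CH2), via alkenylcopper intermediate 11 (not isolated)
Conditions: CuCl (10 mol%), Xantphos (10 mol%), B2pin2 (1.3 equiv), NaOt-Bu (1.3 equiv), THF (0.02 M), rt
Reagents that add atoms: bis(pinacolato)diboron, CC1(C)OB(OC1(C)C)B1OC(C)(C)C(C)(C)O1
Why: The boryl–copper species LCu–Bpin (monovalent copper, L = Xantphos) should add syn across the C6≡C7 triple bond with boron on the methyl-bearing C7 and copper on C6 (the usual sense for propargylic ethers, copper next to the carbon carrying the electron-withdrawing silyloxy group), and the configurationally stable alkenylcopper then displaces the primary iodide at C5 with retention at the sp2 carbon. The closest known reaction type is the copper-catalysed alkylboration (carboboration) of internal alkynes, including its intramolecular borylative cyclizations of alkynes bearing a tethered alkyl halide. The six-membered carbocycle is closed in the 6-exo-tet mode at C5 (exo-dig with respect to the alkyne). No stereocentre is created; the geometry of the new tetrasubstituted alkene (C5 cis to boron, methyl cis to C1) follows from the syn addition, C4 is untouched, and both C1 epimers cyclize and converge later. The step needs regiocontrol of the borylcupration and chemoselectivity over direct borylation of the C–I bond and over loss of silyloxide to an allene: only the regioisomer with copper on C6 can cyclize, the cis C2=C3 bond holds C5 next to C6, alkyne borylcupration is faster than C–I borylation, and a silyl ether is a poor leaving group.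

**Step 7**
Reactants: 13 4-methylpent-3-en-1-ol
Product: 14 4-methylpent-3-en-1-yl N,N-diisopropylcarbamate
Conditions: i-Pr2NCOCl, Et3N, CH2Cl2, reflux
Reagents that add atoms: N,N-diisopropylcarbamoyl chloride, CC(C)N(C(C)C)C(Cl)=O
Why: Carbamoylation of the primary alcohol gives the Hoppe carbamate that directs α-lithiation in step 8.

**Step 8**
Reactants: 12 cyclic alkenyl pinacol boronate; 14 4-methylpent-3-en-1-yl N,N-diisopropylcarbamate
Product: 18 (2E,3S)-2-[(5R)-4-methyl-2,5-bis(triethylsilyloxy)-3-(triisopropylsilyloxy)cyclohex-3-en-1-ylidene]-6-methylhept-5-en-3-ol, via lithiated carbamate 15 (not isolated), via lithium boronate complex 16 (not isolated), via allylic boronic ester 17 (not isolated)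
Conditions: 14 (1.4 equiv), s-BuLi, (+)-sparteine, Et2O, −78 °C; then 12, −78 °C; MgBr2·OEt2, warm to reflux; then NaOH, H2O2, THF, 0 °C
Reagents that add atoms: hydrogen peroxide, OO
Why: Hoppe–Matteson–Aggarwal lithiation–borylation: s-BuLi/(+)-sparteine removes the pro-R hydrogen next to the carbamate oxygen, the configurationally stable organolithium is borylated by 12 with retention, the alkenyl group migrates from boron to carbon with inversion and with retention of alkene geometry (1,2-metallate rearrangement expelling the carbamate), and stereoretentive oxidation of the allylic boronic ester should give the 8S alcohol under reagent control.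

**Step 9**
Reactants: 18 allylic alcohol; 19 angelic acid [(2Z)-2-methylbut-2-enoic acid]
Product: 21 (2E,3S)-2-[(5R)-4-methyl-2,5-bis(triethylsilyloxy)-3-(triisopropylsilyloxy)cyclohex-3-en-1-ylidene]-6-methylhept-5-en-3-yl (2Z)-2-methylbut-2-enoate, via mixed anhydride 20 (not isolated)
Conditions: 19, 2,4,6-Cl3C6H2COCl, Et3N, toluene, rt; then 18, toluene, 75 °C (no DMAP)
Reagents that add atoms: none
Why: Acylation of the hindered allylic alcohol by the preformed angelic 2,4,6-trichlorobenzoic mixed anhydride (Yamaguchi-type esterification run without a nucleophilic catalyst) is the established way to transfer the (Z)-2-methylbut-2-enoyl group without isomerisation to the tiglate.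

**Step 10**
Reactants: 21 tris-silylated angelate
Product: 22 (2E,3S)-2-[(5R)-2,5-dihydroxy-4-methyl-3-oxocyclohexylidene]-6-methylhept-5-en-3-yl (2Z)-2-methylbut-2-enoate (epimers at the two carbons flanking the ketone)
Conditions: HF·pyridine, pyridine, THF, 0 °C to rt
Reagents that add atoms: none
Why: Fluoride-mediated cleavage of both triethylsilyl ethers and of the silyl enol ether (protodesilylation to the C2 ketone); the configurations at C1 and C3 are irrelevant because both carbons become sp2 in step 11.

**Step 11**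
Reactants: 22 α-hydroxy ketone
Product: 24 (2E,3S)-2-[(5R)-3,5-dihydroxy-4-methyl-2-oxocyclohex-3-en-1-ylidene]-6-methylhept-5-en-3-yl (2Z)-2-methylbut-2-enoate, via diketone 23 (not isolated)
Conditions: Cu(OAc)2 (2.1 equiv), MeOH, 40 °C, argon
Reagents that add atoms: none
Why: Copper-diacetate oxidation of an acyloin to the α-diketone through the chelated enediolate touches only the C1 carbinol, which is α to the C2 ketone, and leaves the β-positioned C4 carbinol alone; the diketone then enolises toward C3, its only α-carbon bearing hydrogen, to give the diosphenol.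

**Step 12**
Reactants: 24 diosphenol
Product: 25 (2E,3S)-2-[(5R)-3-acetoxy-5-hydroxy-4-methyl-2-oxocyclohex-3-en-1-ylidene]-6-methylhept-5-en-3-yl (2Z)-2-methylbut-2-enoate (CNP0389456.1)
Conditions: Ac2O (1.1 equiv), Et3N, CH2Cl2, −40 to 0 °C
Reagents that add atoms: acetic anhydride, CC(=O)OC(C)=O
Why: Selective enol acetylation: the diosphenol hydroxyl, with acidity close to a phenol, is acylated through its enolate far faster than the secondary C4 alcohol when no nucleophilic acylation catalyst is present.

**Compound list**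

1 | 2-oxobutanoic acid | CCC(=O)C(=O)O | starting material
2 | chloroacetaldehyde | ClCC=O | starting material
3 | (4S)-5-chloro-4-hydroxy-3-methyl-2-oxopentanoic acid (aldol adduct, C3 epimers, not isolated) | CC(C(=O)C(=O)O)[C@H](O)CCl | intermediate
4 | (5S)-5-(chloromethyl)-3-hydroxy-4-methylfuran-2(5H)-one | O=C1O[C@H](CCl)C(C)=C1O | intermediate
5 | (5S)-5-(chloromethyl)-4-methyl-3-(triisopropylsilyloxy)furan-2(5H)-one | O=C1O[C@H](CCl)C(C)=C1O[Si](C(C)C)(C(C)C)C(C)C | intermediate
6 | 1-propynylmagnesium bromide | CC#C[Mg]Br | starting material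
7 | diisobutylaluminium lactolate of 5 (anomers, not isolated) | CC(C)C[Al](CC(C)C)OC1O[C@H](CCl)C(C)=C1O[Si](C(C)C)(C(C)C)C(C)C | intermediate
8 | (2S,3E)-1-chloro-3-methyl-4-(triisopropylsilyloxy)oct-3-en-6-yne-2,5-diol (the two carbinol carbons cis on the alkene; propargylic epimers) | ClC[C@@H](O)/C(C)=C(O[Si](C(C)C)(C(C)C)C(C)C)\C(O)C#CC | intermediate
9 | (2S,3E)-1-chloro-3-methyl-2,5-bis(triethylsilyloxy)-4-(triisopropylsilyloxy)oct-3-en-6-yne (propargylic epimers) | ClC[C@@H](O[Si](CC)(CC)CC)/C(C)=C(O[Si](C(C)C)(C(C)C)C(C)C)\C(O[Si](CC)(CC)CC)C#CC | intermediate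
10 | (2S,3E)-1-iodo-3-methyl-2,5-bis(triethylsilyloxy)-4-(triisopropylsilyloxy)oct-3-en-6-yne (propargylic epimers) | IC[C@@H](O[Si](CC)(CC)CC)/C(C)=C(O[Si](C(C)C)(C(C)C)C(C)C)\C(O[Si](CC)(CC)CC)C#CC | intermediate
11 | β-boryl alkenylcopper intermediate, copper and boron cis (Xantphos on copper omitted from the SMILES; not isolated) | IC[C@@H](O[Si](CC)(CC)CC)/C(C)=C(O[Si](C(C)C)(C(C)C)C(C)C)\C(O[Si](CC)(CC)CC)/C([Cu])=C(\C)B1OC(C)(C)C(C)(C)O1 | intermediate
12 | 2-[(1Z)-1-{(5R)-4-methyl-2,5-bis(triethylsilyloxy)-3-(triisopropylsilyloxy)cyclohex-3-en-1-ylidene}ethyl]-4,4,5,5-tetramethyl-1,3,2-dioxaborolane (C1 epimers) | CC1(C)OB(OC1(C)C)/C(C)=C2\C[C@@H](O[Si](CC)(CC)CC)C(C)=C(O[Si](C(C)C)(C(C)C)C(C)C)C2O[Si](CC)(CC)CC | intermediate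
13 | 4-methylpent-3-en-1-ol | CC(C)=CCCO | starting material
14 | 4-methylpent-3-en-1-yl N,N-diisopropylcarbamate | CC(C)=CCCOC(=O)N(C(C)C)C(C)C | intermediate
15 | (R)-α-lithiated carbamate, (+)-sparteine complex (sparteine omitted from the SMILES; not isolated) | [Li][C@H](CC=C(C)C)OC(=O)N(C(C)C)C(C)C | intermediate
16 | lithium boronate complex from 15 and 12 (not isolated) | [Li+].CC(C)N(C(C)C)C(=O)O[C@@H](CC=C(C)C)[B-]1(OC(C)(C)C(C)(C)O1)/C(C)=C2\C[C@@H](O[Si](CC)(CC)CC)C(C)=C(O[Si](C(C)C)(C(C)C)C(C)C)C2O[Si](CC)(CC)CC | intermediate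
17 | allylic pinacol boronic ester, 8S, alkene E (not isolated) | CC1(C)OB(OC1(C)C)[C@@H](CC=C(C)C)/C(C)=C2\C[C@@H](O[Si](CC)(CC)CC)C(C)=C(O[Si](C(C)C)(C(C)C)C(C)C)C2O[Si](CC)(CC)CC | intermediate
18 | (2E,3S)-2-[(5R)-4-methyl-2,5-bis(triethylsilyloxy)-3-(triisopropylsilyloxy)cyclohex-3-en-1-ylidene]-6-methylhept-5-en-3-ol (C1 epimers) | O[C@@H](CC=C(C)C)/C(C)=C1\C[C@@H](O[Si](CC)(CC)CC)C(C)=C(O[Si](C(C)C)(C(C)C)C(C)C)C1O[Si](CC)(CC)CC | intermediate
19 | angelic acid, (2Z)-2-methylbut-2-enoic acid | C/C=C(/C)C(=O)O | starting material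
20 | (2Z)-2-methylbut-2-enoic 2,4,6-trichlorobenzoic anhydride (not isolated) | C/C=C(/C)C(=O)OC(=O)c1c(Cl)cc(Cl)cc1Cl | intermediate
21 | (2E,3S)-2-[(5R)-4-methyl-2,5-bis(triethylsilyloxy)-3-(triisopropylsilyloxy)cyclohex-3-en-1-ylidene]-6-methylhept-5-en-3-yl (2Z)-2-methylbut-2-enoate (C1 epimers) | C/C=C(/C)C(=O)O[C@@H](CC=C(C)C)/C(C)=C1\C[C@@H](O[Si](CC)(CC)CC)C(C)=C(O[Si](C(C)C)(C(C)C)C(C)C)C1O[Si](CC)(CC)CC | intermediate
22 | (2E,3S)-2-[(5R)-2,5-dihydroxy-4-methyl-3-oxocyclohexylidene]-6-methylhept-5-en-3-yl (2Z)-2-methylbut-2-enoate (C1 and C3 epimers) | C/C=C(/C)C(=O)O[C@@H](CC=C(C)C)/C(C)=C1\C[C@@H](O)C(C)C(=O)C1O | intermediate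
23 | (2E,3S)-2-[(5R)-5-hydroxy-4-methyl-2,3-dioxocyclohexylidene]-6-methylhept-5-en-3-yl (2Z)-2-methylbut-2-enoate (C3 epimers, not isolated) | C/C=C(/C)C(=O)O[C@@H](CC=C(C)C)/C(C)=C1\C[C@@H](O)C(C)C(=O)C1=O | intermediate
24 | (2E,3S)-2-[(5R)-3,5-dihydroxy-4-methyl-2-oxocyclohex-3-en-1-ylidene]-6-methylhept-5-en-3-yl (2Z)-2-methylbut-2-enoate | C/C=C(/C)C(=O)O[C@@H](CC=C(C)C)/C(C)=C1\C[C@@H](O)C(C)=C(O)C1=O | intermediate
25 | (2E,3S)-2-[(5R)-3-acetoxy-5-hydroxy-4-methyl-2-oxocyclohex-3-en-1-ylidene]-6-methylhept-5-en-3-yl (2Z)-2-methylbut-2-enoate, CNP0389456.1 | C/C=C(/C)C(=O)O[C@@H](CC=C(C)C)/C(C)=C1\C[C@@H](O)C(C)=C(OC(C)=O)C1=O | target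

**Step count and risks**

Total step count: 12 (11 in the main line plus the one-step preparation of carbamate 14).
Longest linear sequence: 11 steps (steps 1–6 and 8–12).

Steps most likely to fail:

Step 6. The six-membered ring closure of the alkenylcopper may be outrun by its protonation, by loss of silyloxide to an allene, or by direct borylation of the carbon–iodine bond, and the borylcupration may take the wrong regiochemistry. The fallback sets out from chloride 9 and returns at boronate 12. Syn-diboration of the alkyne with B2pin2 under Pt(PPh3)4 catalysis (toluene, 80 °C; the alkyl chloride is inert) should give the cis-1,2-diboryl alkene F1. Halide exchange (NaI, 2-butanone, 80 °C) gives the iodide F2. An intramolecular alkyl–alkenyl Suzuki–Miyaura coupling (Pd(OAc)2, P(t-Bu)2Me, KOt-Bu, tert-amyl alcohol, high dilution) then closes the ring, because only the boron on C6 can reach C5; the boron on C7 stays cis to the new ring bond, which is compound 12. This replaces the alkylation of an alkenylcopper by an oxidative-addition/transmetalation sequence and removes the regiochemical question.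

Step 8. Boronate-complex formation at the hindered tetrasubstituted alkenyl boronate may be slow, so that the lithiated carbamate decomposes before the 1,2-migration, or the enantiomeric purity at C8 may erode. The fallback sets out from 12 and returns at 18. Ipso-iododeboronation with N-iodosuccinimide (MeCN, 0 °C, retention) gives the alkenyl iodide F3. Nozaki–Hiyama–Kishi coupling (CrCl2, catalytic NiCl2, DMF) with 4-methylpent-3-enal F4, made by Dess–Martin oxidation of 13, gives the allylic alcohols F5 as a mixture at C8. Dess–Martin oxidation gives the enone F6, and reduction with (R)-2-methyl-CBS-oxazaborolidine and catecholborane (toluene, −78 °C; the tetrasubstituted alkenyl group acts as the large substituent) should return the 8S alcohol 18.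

Step 1. Enantiofacial control may be poor with this α-chloro aldehyde, and the amine catalyst may be lost to N-alkylation or to self-condensation of the aldehyde. The fallback sets out from 1 and 2 and returns at 5. The same aldol/lactonisation run with an achiral amine salt (pyrrolidinium acetate, THF) gives the racemic butenolide F7. Silylation as in step 2 gives the racemic silyl ether F8, which is resolved by preparative chromatography on a chiral stationary phase (supercritical CO2/alcohol); the (S)-enantiomer is compound 5.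

**Further compounds**

F1 | step 6 | (2S,3E,6Z)-1-chloro-3-methyl-6,7-bis(4,4,5,5-tetramethyl-1,3,2-dioxaborolan-2-yl)-2,5-bis(triethylsilyloxy)-4-(triisopropylsilyloxy)octa-3,6-diene (boron atoms cis; C5 epimers) | ClC[C@@H](O[Si](CC)(CC)CC)/C(C)=C(O[Si](C(C)C)(C(C)C)C(C)C)\C(O[Si](CC)(CC)CC)/C(B1OC(C)(C)C(C)(C)O1)=C(\C)B1OC(C)(C)C(C)(C)O1
F2 | step 6 | (2S,3E,6Z)-1-iodo-3-methyl-6,7-bis(4,4,5,5-tetramethyl-1,3,2-dioxaborolan-2-yl)-2,5-bis(triethylsilyloxy)-4-(triisopropylsilyloxy)octa-3,6-diene (boron atoms cis; C5 epimers) | IC[C@@H](O[Si](CC)(CC)CC)/C(C)=C(O[Si](C(C)C)(C(C)C)C(C)C)\C(O[Si](CC)(CC)CC)/C(B1OC(C)(C)C(C)(C)O1)=C(\C)B1OC(C)(C)C(C)(C)O1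
F3 | step 8 | (5R)-1-[(1E)-1-iodoethylidene]-4-methyl-2,5-bis(triethylsilyloxy)-3-(triisopropylsilyloxy)cyclohex-3-ene (iodine cis to the ring CH2; C2 epimers) | I/C(C)=C1\C[C@@H](O[Si](CC)(CC)CC)C(C)=C(O[Si](C(C)C)(C(C)C)C(C)C)C1O[Si](CC)(CC)CC
F4 | step 8 | 4-methylpent-3-enal | CC(C)=CCC=O
F5 | step 8 | (2E)-2-[(5R)-4-methyl-2,5-bis(triethylsilyloxy)-3-(triisopropylsilyloxy)cyclohex-3-en-1-ylidene]-6-methylhept-5-en-3-ol (mixture at the carbinol carbon) | OC(CC=C(C)C)/C(C)=C1\C[C@@H](O[Si](CC)(CC)CC)C(C)=C(O[Si](C(C)C)(C(C)C)C(C)C)C1O[Si](CC)(CC)CC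
F6 | step 8 | (2E)-2-[(5R)-4-methyl-2,5-bis(triethylsilyloxy)-3-(triisopropylsilyloxy)cyclohex-3-en-1-ylidene]-6-methylhept-5-en-3-one | O=C(CC=C(C)C)/C(C)=C1\C[C@@H](O[Si](CC)(CC)CC)C(C)=C(O[Si](C(C)C)(C(C)C)C(C)C)C1O[Si](CC)(CC)CC
F7 | step 1 | racemic 5-(chloromethyl)-3-hydroxy-4-methylfuran-2(5H)-one | O=C1OC(CCl)C(C)=C1O
F8 | step 1 | racemic 5-(chloromethyl)-4-methyl-3-(triisopropylsilyloxy)furan-2(5H)-one | O=C1OC(CCl)C(C)=C1O[Si](C(C)C)(C(C)C)C(C)C
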